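The set-ups take the same amounts, 0.10 M of substrate, 5.00 equiv of partner and 7.9 mol% of free catalyst, so they differ in vessel and in when these amounts meet.

| setting | violet | ochre | grey | green | gamma | eta | alpha | delta |
|---|---|---|---|---|---|---|---|---|
| substrate | 0.10 M | 0.10 M | 0.10 M | 0.10 M | 0.10 M | 0.10 M | 0.10 M (fed, over 20.0 min) | 0.10 M |
| partner | 5 equiv | 5 equiv | 5 equiv | 10 equiv | 5.00 equiv | 5.00 equiv (fed, over 20.0 min) | 5.00 equiv | 5.00 equiv |
| free catalyst | 7.9 mol% | 4 mol% | 5.9 mol% | 7.9 mol% | 7.9 mol% | 7.9 mol% | 7.9 mol% | 7.9 mol% |
| remark | run made earlier | run made earlier | run made earlier | run made earlier | one stirred flow tank at steady state, fed with the mixture as stated, mean residence time 25 min | all but partner at the start; partner goes in evenly over 20.0 min, the run ends at 25 min | a stirred flask in which substrate is dosed at a steady rate over 20.0 min without added volume, worked up at 25 min | everything together in a closed stirred flask, run for 25 min |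
| time |  |  |  |  |  | 25 min | 25 min | 25 min |

- violet (time / min: product / %): 2.00: 16.6; 5.00: 41.5; 10.0: 73.4; 25.0: 99.0
- ochre (time / min: product / %): 5.00: 22.7; 10.0: 43.1; 15.0: 60.6; 20.0: 74.7
- grey (time / min: product / %): 5.00: 31.8; 10.0: 59.2; 15.0: 80.0; 20.0: 91.2
- green (time / min: product / %): 5.00: 45.7; 10.0: 79.8; 15.0: 95.4; 20.0: 99.3

(standard deviation of a reading: 0.3 percentage points)

- the stated concentrations are those of everything mixed, before any reaction; amounts are the same in each set-up
- the numbers in the tables scatter with a standard deviation of 0.3 percentage points
- the feed brings no volume worth counting
- the earlier runs were made in a closed, stirred flask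

* the set-up with the highest amount of product at the outlet or at the end, in percent of the substrate put in ("none" if the first two lie within 2 percentage points) (gamma / eta / alpha / delta / none)
* amount of product at the outlet or at the end, in percent of the substrate put in, gamma
* amount of product at the outlet or at the end, in percent of the substrate put in, eta
* amount of product at the outlet or at the end, in percent of the substrate put in, alpha
* amount of product at the outlet or at the end, in percent of the substrate put in, delta

The violet run climbs in a straight line at first, with 16.6 % at 2.00 min and 41.5 % at 5.00 min. From this we read a turnover frequency, moles of product per mole of free catalyst charged per minute, of 1.05 min⁻¹. The ochre run, at about half the loading, reads 1.14 min⁻¹, but we keep the violet figure, whose loading is the one in these flasks. For delta, that frequency times loading times time gives 2.08. This turnover cover says how many times the catalyst, at its early pace, could work through the charged substrate.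

Our rule of thumb takes the cover as the fraction converted. In the violet run it holds at 2.00 min, where the line says 16.6 % against the reading of 16.6 %, but at 10.0 min the violet line says 83.0 % and the reading is 73.4 %, a ratio of 0.884, so the rule has ended by that cover. Beyond it, the cover says merely that the catalyst has time to spare, and delta repeats the violet run, so we expect about 99.0 %. In alpha the catalyst's early pace is faster than the substrate arrives, with a cover of 1.66 over the dosing time, so we expect alpha a little under delta. Eta lies past a second border: at 5.00 min it has received a quarter of its partner, while the earlier runs were charged at the start with 5 equiv or 10 equiv. We therefore give eta no figure.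

The forecast gives 83 % for gamma, 95 % for eta, 90 % for alpha and 99 % for delta, with delta best. For eta it judged that “partner is starved early” and stepped the run by hand.

The simulation gives 84.5 % for gamma, 83.1 % for eta, 92.8 % for alpha and 99.2 % for delta, so delta is best and eta stands 12 percentage points under the forecast.

substrate + free catalyst → catalyst intermediate A (k = 0.840 M⁻¹ s⁻¹); catalyst intermediate B → free catalyst + product (k = 0.0370 s⁻¹); partner + catalyst intermediate A ⇌ catalyst intermediate B (K = 6.20 M⁻¹, k = 1.10 M⁻¹ s⁻¹); 2 catalyst intermediate A → spent catalyst (k = 0.200 M⁻¹ s⁻¹) Eta ends with 43.3 % of its catalyst spent, far more than the 7.17 % in delta at the same time. The neighbouring flask, delta with 2 mol% of free catalyst, has a cover of 0.525, below the border, so the rule of thumb reads 52.5 %. That flask gives 52.5 %, with 46 % of its substrate still there unbound.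

All runs come from a simulation for substances that don't exist; noise was put on by code.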